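**Plan**
1. Retrosynthesis: the C8 ester, the C13 acetate and the C1 hemiketal hydroxyl (carried as a methyl ketal) come off first; the ten-membered ring is then opened at C5=C6, the chain is cut at C7–C8 (butenolide from tetronic acid) and at C1–C10, and the oxolane is opened at C1–O to a hydroxy ketone derived from (R)-linalool.
2. Enabling feature: the C5=C6 ylidene is the dehydrated vinylogous aldol of the butenolide γ-carbon C6 with an aldehyde at C5. C5 hangs on the quaternary oxolane carbon C4, so this aldehyde cannot enolise, and the cis-2,5-disubstituted oxolane ring and the flat butenolide ring fold the chain for closure.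
3. Forward: linalool supplies C1–C5 and C15; propargylation at C1 brings C8–C10 and C14; oxidation and methanolysis close the oxolane ring; the alkyne becomes the C8 aldehyde, to which the butenolide ring is coupled; cleavage of the vinyl group gives the C5 aldehyde; the C5–C6 closure forms the ten-membered ring last, before the esters are adjusted.
4. Stereochemistry: C4 from (R)-linalool; C10 from (S)-but-3-yn-2-yl mesylate by chirality transfer; C8 from a ligand-controlled Ni/Cr addition; C1 by equilibrium ketalisation, fixed in the end by the oxygen bridge; the C5=C6 geometry by the bridged ring; the side-chain alkene by a stabilised Wittig reaction.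

Key step: step 14

Remark: germacrane numbering is used (C1 ketal carbon, C4 quaternary oxolane carbon, C5=C6 ylidene, C7=C11 butenolide alkene, C8 carbinol, C10 methine, C12 lactone carbonyl, C13 oxymethyl); it is assumed that the ketalisation of step 6 gives both C1 epimers under equilibrium control, so that the unwanted one can be separated and resubmitted.

Step 1
Reactants: 1 (R)-(−)-linalool
Product: 2 (3R)-3,7-dimethyl-3-(trimethylsilyloxy)octa-1,6-diene
Conditions: Me3SiCl, imidazole, DMF, 0 °C to rt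
Reagents that add atoms: chlorotrimethylsilane, C[Si](C)(C)Cl
Why: Silyl ether formation masks the tertiary allylic alcohol so that the aldehyde made next stays open-chain instead of closing to a lactol, and C4 (R) is taken unchanged from linalool.

Step 2
Reactants: 2 (3R)-3,7-dimethyl-3-(trimethylsilyloxy)octa-1,6-diene
Product: 4 (4R)-4-methyl-4-(trimethylsilyloxy)hex-5-enal, via ozonide 3 (not isolated)
Conditions: O3, CH2Cl2, −78 °C, Sudan Red 7B end-point; then PPh3, −78 °C to rt
Reagents that add atoms: ozone, [O-][O+]=O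
Why: Ozonolysis with a dye end-point cleaves the electron-rich trisubstituted alkene well before the vinyl group next to the silyloxy-bearing quaternary carbon, and reduction of the ozonide gives the C1 aldehyde.

Step 3
Reactants: 5 (S)-but-3-yn-2-ol
Product: 6 (S)-but-3-yn-2-yl methanesulfonate
Conditions: MeSO2Cl, Et3N, CH2Cl2, −78 to 0 °C
Reagents that add atoms: methanesulfonyl chloride, CS(=O)(=O)Cl
Why: Mesylation at oxygen keeps the carbinol configuration and gives the propargylic leaving group needed for the allenylzinc reagent.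

Step 4
Reactants: 4 (4R)-4-methyl-4-(trimethylsilyloxy)hex-5-enal; 6 (S)-but-3-yn-2-yl methanesulfonate
Product: 9 (3R,4S,7R)-3,7-dimethylnon-8-en-1-yne-4,7-diol, via allenylzinc 7 (not isolated), via trimethylsilyl ether 8 (not isolated)
Conditions: Pd(OAc)2 (5 mol %), PPh3 (5 mol %), Et2Zn (3 equiv), THF, −78 to −20 °C; aq. NH4Cl; then K2CO3, MeOH, rt
Reagents that add atoms: none
Why: In this Marshall propargylation zerovalent palladium displaces the mesylate anti (SN2′), transmetallation gives the (aR)-allenylzinc 7, and its addition through a cyclic SE2′ transition state sets C10 (R) with net inversion of the mesylate centre and gives mainly the anti (C1 S) carbinol, whose C1 configuration is erased in step 5, before base methanolysis frees the tertiary alcohol.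

Step 5
Reactants: 9 (3R,4S,7R)-3,7-dimethylnon-8-en-1-yne-4,7-diol
Product: 10 (3R,7R)-7-hydroxy-3,7-dimethylnon-8-en-1-yn-4-one (in equilibrium with its five-membered cyclic hemiketal)
Conditions: Dess–Martin periodinane, CH2Cl2, 0 °C
Reagents that add atoms: none
Why: Dess–Martin oxidation touches only the secondary alcohol, and because no base is present and the γ-hydroxy ketone rests largely as its hemiketal, the propargylic C10 centre should not enolise or isomerise to the allenyl ketone.

Step 6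
Reactants: 10 (3R,7R)-7-hydroxy-3,7-dimethylnon-8-en-1-yn-4-one
Product: 11 (2S,5R)-2-[(2R)-but-3-yn-2-yl]-2-methoxy-5-methyl-5-vinyloxolane
Conditions: PPTS (cat.), MeOH, 3 Å molecular sieves, rt
Reagents that add atoms: methanol, CO
Why: Acid-catalysed mixed-ketal formation from the hemiketal is under thermodynamic control and is expected to give both C1 epimers, which interconvert under the same conditions, so the (2S) epimer with the butynyl group cis to the vinyl group is separated and the other is resubmitted.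

Step 7
Reactants: 11 (2S,5R)-2-[(2R)-but-3-yn-2-yl]-2-methoxy-5-methyl-5-vinyloxolane
Product: 13 (3R)-3-[(2S,5R)-2-methoxy-5-methyl-5-vinyloxolan-2-yl]butanal, via alkenylborane 12 (not isolated)
Conditions: Cy2BH (1.2 equiv), THF, 0 °C; then H2O2, pH 7 phosphate buffer, 0 °C
Reagents that add atoms: hydrogen peroxide, OO
Why: Anti-Markovnikov hydroboration of the terminal alkyne by the bulky dialkylborane is faster than attack on the hindered vinyl group, and buffered oxidation of the alkenylborane gives the C8 aldehyde with the ketal intact.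

Step 8
Reactants: 14 tetronic acid
Product: 16 4-bromo-2-oxo-2,5-dihydrofuran-3-carbaldehyde, via iminium salt 15 (not isolated)
Conditions: DMF, PBr3, CHCl3, 0 to 60 °C; then ice-water, NaHCO3
Reagents that add atoms: N,N-dimethylformamide, CN(C)C=O; phosphorus tribromide, BrP(Br)Br; water, O
Why: Vilsmeier–Haack–Arnold haloformylation formylates the nucleophilic C3 of the cyclic β-keto lactone and turns the C4 enol into the vinyl bromide, as it does with 4-hydroxycoumarin and cyclic 1,3-diones.

Step 9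
Reactants: 16 4-bromo-2-oxo-2,5-dihydrofuran-3-carbaldehyde
Product: 17 4-bromo-3-(hydroxymethyl)furan-2(5H)-one
Conditions: NaBH4, CeCl3·7H2O, THF/MeOH, −78 °C
Reagents that add atoms: none
Why: Luche reduction is 1,2-selective for the aldehyde and should leave the β-bromo butenolide untouched at low temperature.

Step 10
Reactants: 17 4-bromo-3-(hydroxymethyl)furan-2(5H)-one
Product: 18 4-bromo-3-({[tert-butyl(dimethyl)silyl]oxy}methyl)furan-2(5H)-one
Conditions: tBuMe2SiOTf, 2,6-lutidine, CH2Cl2, −78 °C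
Reagents that add atoms: tert-butyldimethylsilyl trifluoromethanesulfonate, CC(C)(C)[Si](C)(C)OS(=O)(=O)C(F)(F)F
Why: Silylation with a non-nucleophilic base protects the C13 alcohol without substitution of the vinylogous acyl bromide, and the silyl ether later gives the furanolate nothing to expel.

Step 11
Reactants: 13 (3R)-3-[(2S,5R)-2-methoxy-5-methyl-5-vinyloxolan-2-yl]butanal; 18 4-bromo-3-({[tert-butyl(dimethyl)silyl]oxy}methyl)furan-2(5H)-one
Product: 20 3-({[tert-butyl(dimethyl)silyl]oxy}methyl)-4-{(1S,3R)-1-hydroxy-3-[(2S,5R)-2-methoxy-5-methyl-5-vinyloxolan-2-yl]butyl}furan-2(5H)-one, via alkenylchromium 19 (not isolated)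
Conditions: CrCl2 (4 equiv), NiCl2 (2 mol %), chiral (4-isopropyloxazolin-2-yl)aryl methanesulfonamide ligand (4 equiv, antipode for Re-face attack), Et3N, THF, rt
Reagents that add atoms: none
Why: In this Nozaki–Hiyama–Kishi coupling zerovalent nickel inserts into the activated C7–Br bond, transmetallation gives the alkenylchromium 19 (trivalent chromium), which adds only to the aldehyde, and the chiral sulfonamide ligand on chromium directs attack to the Re face of 13 to set C8 (S).

Step 12
Reactants: 20 the C8 alcohol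
Product: 21 3-({[tert-butyl(dimethyl)silyl]oxy}methyl)-4-{(1S,3R)-1-{[tert-butyl(dimethyl)silyl]oxy}-3-[(2S,5R)-2-methoxy-5-methyl-5-vinyloxolan-2-yl]butyl}furan-2(5H)-one
Conditions: tBuMe2SiOTf, 2,6-lutidine, CH2Cl2, −78 °C
Reagents that add atoms: tert-butyldimethylsilyl trifluoromethanesulfonate, CC(C)(C)[Si](C)(C)OS(=O)(=O)C(F)(F)F
Why: Silyl triflate with lutidine silylates the hindered allylic alcohol at −78 °C, a temperature at which mixed methyl ketals survive this reagent.

Step 13
Reactants: 21 the C8,C13-bis-silyl ether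
Product: 23 (2R,5S)-5-{(2R,4S)-4-{[tert-butyl(dimethyl)silyl]oxy}-4-[4-({[tert-butyl(dimethyl)silyl]oxy}methyl)-5-oxo-2,5-dihydrofuran-3-yl]butan-2-yl}-5-methoxy-2-methyloxolane-2-carbaldehyde, via ozonide 22 (not isolated)
Conditions: O3, CH2Cl2, −78 °C, Sudan Red 7B end-point; then PPh3, −78 °C to rt
Reagents that add atoms: ozone, [O-][O+]=O
Why: Ozonolysis picks the vinyl group because the only other alkene is the electron-poor tetrasubstituted butenolide double bond, and it unveils the C5 aldehyde on the quaternary C4.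

Step 14
Reactants: 23 the C5 aldehyde tethered to the C6-unsubstituted butenolide
Product: 26 (1S,4R,5E,8S,10R)-8,13-bis{[tert-butyl(dimethyl)silyl]oxy}-1,4-epoxy-1-methoxygermacra-5,7(11)-dien-12,6-olide, via silyloxyfuran 24 (not isolated), via silyl aldol 25 (not isolated)
Conditions: tBuMe2SiOTf (3 equiv), iPr2NEt (6 equiv), CH2Cl2, slow addition of 23 (final 1 mM), −78 to −40 °C; then DBU, −40 °C to rt
Reagents that add atoms: none
Why: Proposed new method: soft enolisation by tBuMe2SiOTf/iPr2NEt turns the butenolide into the aromatic 2-silyloxyfuran 24, whose C6 terminus adds in a vinylogous Mukaiyama aldol step to the silyl-activated C5 aldehyde (not enolisable, since C4 is quaternary), and DBU then removes the acidic C6–H of the silyl aldol 25 and expels silanolate (E1cB) to give the conjugated ylidene irreversibly. The closest known reaction type is the one-pot silyl triflate/amine vinylogous aldol of butenolides with aldehydes followed by DBU elimination, established between two molecules; using it to close a ring is the new element. The ten-membered carbocycle (a nine-membered ring when counted through the oxolane oxygen) closes 10-exo-trig with respect to the carbonyl, helped by slow addition at high dilution and by two turn elements, the cis-2,5-disubstituted oxolane and the planar butenolide. No stereocentre is created for keeps: the C5 and C6 centres of 25 are both erased, so every diastereomer of 25 converges on one alkene. The step needs reaction at C6 and not C8, which the aromatic silyloxyfuran secures; it needs the C5=C6 geometry with C4 cis to C7, which the oxygen-bridged ring should impose because it is too small to hold the trans alkene without strain; and it needs an intact C1 ketal, which is why the triflate acts only at −78 to −40 °C and is quenched by DBU before warming. C13 stays a silyl ether so that the electron-rich furan has no leaving group to expel.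

Step 15
Reactants: 26 the C1 methyl ketal of the core with C8 and C13 silyl ethers
Product: 27 (1S,4R,5E,8S,10R)-1,4-epoxy-8,13-dihydroxy-1-methoxygermacra-5,7(11)-dien-12,6-olide
Conditions: HF·pyridine, pyridine, THF, 0 °C to rt
Reagents that add atoms: none
Why: Buffered fluoride desilylation removes both silyl ethers while the ketal and the base-sensitive enol lactone are spared.

Step 16
Reactants: 27 the C8,C13-diol
Product: 28 (1S,4R,5E,8S,10R)-13-acetoxy-1,4-epoxy-8-hydroxy-1-methoxygermacra-5,7(11)-dien-12,6-olide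
Conditions: AcCl (1.05 equiv), 2,4,6-collidine, CH2Cl2, −78 °C
Reagents that add atoms: acetyl chloride, CC(=O)Cl
Why: Acylation with a weak hindered base at low temperature is selective for the primary allylic alcohol over the hindered secondary C8 alcohol.

Step 17
Reactants: 29 {[tert-butyl(dimethyl)silyl]oxy}acetaldehyde; 30 ethyl 2-(triphenyl-λ5-phosphanylidene)propanoate
Product: 31 ethyl (2E)-4-{[tert-butyl(dimethyl)silyl]oxy}-2-methylbut-2-enoate
Conditions: CH2Cl2, rt
Reagents that add atoms: none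
Why: Wittig olefination with the stabilised α-methyl ylide gives the (E)-trisubstituted enoate of the side chain.

Step 18
Reactants: 31 ethyl (2E)-4-{[tert-butyl(dimethyl)silyl]oxy}-2-methylbut-2-enoate
Product: 32 (2E)-4-{[tert-butyl(dimethyl)silyl]oxy}-2-methylbut-2-enoic acid
Conditions: LiOH, THF/H2O, 0 °C to rt; then 1 M HCl to pH 4, 0 °C
Reagents that add atoms: lithium hydroxide, [Li+].[OH-]
Why: Saponification of the ethyl ester leaves the primary silyl ether, which tolerates cold dilute hydroxide and a brief mild acidification.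

Step 19
Reactants: 28 the 13-acetate with free C8 alcohol; 32 (2E)-4-{[tert-butyl(dimethyl)silyl]oxy}-2-methylbut-2-enoic acid
Product: 34 (1S,4R,5E,8S,10R)-13-acetoxy-8-{[(2E)-4-{[tert-butyl(dimethyl)silyl]oxy}-2-methylbut-2-enoyl]oxy}-1,4-epoxy-1-methoxygermacra-5,7(11)-dien-12,6-olide, via mixed anhydride 33 (not isolated)
Conditions: 32, 2,4,6-trichlorobenzoyl chloride, Et3N, toluene, rt; then 28, DMAP, toluene, rt
Reagents that add atoms: none
Why: Yamaguchi esterification through the mixed anhydride 33 acylates the hindered secondary C8 alcohol under mild conditions that keep the (E)-enoate geometry.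

Step 20
Reactants: 34 the silylated 1-O-methyl precursor
Product: 35 (1S,4R,5E,8S,10R)-13-acetoxy-1,4-epoxy-1-hydroxy-8-{[(2E)-4-hydroxy-2-methylbut-2-enoyl]oxy}germacra-5,7(11)-dien-12,6-olide (CNP0154520.1)
Conditions: 0.5 M HCl, THF/H2O, 0 °C to rt
Reagents that add atoms: water, O
Why: Dilute aqueous acid cleaves the primary silyl ether and exchanges the ketal methoxy group for hydroxyl through the oxocarbenium ion, and the 1,4-oxygen bridge allows only the (1S) hemiketal.

**Compound list**
1 | (R)-(−)-linalool; (3R)-3,7-dimethylocta-1,6-dien-3-ol | C=C[C@](C)(O)CCC=C(C)C | starting material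
2 | (3R)-3,7-dimethyl-3-(trimethylsilyloxy)octa-1,6-diene | C=C[C@](C)(O[Si](C)(C)C)CCC=C(C)C | intermediate
3 | 3,3-dimethyl-5-[(3R)-3-methyl-3-(trimethylsilyloxy)pent-4-enyl]-1,2,4-trioxolane (ozonide; ring carbon unassigned) | C=C[C@](C)(O[Si](C)(C)C)CCC1OOC(C)(C)O1 | intermediate
4 | (4R)-4-methyl-4-(trimethylsilyloxy)hex-5-enal | C=C[C@](C)(O[Si](C)(C)C)CCC=O | intermediate
5 | (S)-but-3-yn-2-ol | C#C[C@H](C)O | starting material
6 | (S)-but-3-yn-2-yl methanesulfonate | C#C[C@H](C)OS(C)(=O)=O | intermediate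
7 | ethyl[(aR)-buta-1,2-dien-1-yl]zinc | CC[Zn]C([H])=[C@]=C([H])C | intermediate
8 | (3R,4S,7R)-3,7-dimethyl-7-(trimethylsilyloxy)non-8-en-1-yn-4-ol | C=C[C@](C)(O[Si](C)(C)C)CC[C@H](O)[C@H](C)C#C | intermediate
9 | (3R,4S,7R)-3,7-dimethylnon-8-en-1-yne-4,7-diol | C=C[C@](C)(O)CC[C@H](O)[C@H](C)C#C | intermediate
10 | (3R,7R)-7-hydroxy-3,7-dimethylnon-8-en-1-yn-4-one | C=C[C@](C)(O)CCC(=O)[C@H](C)C#C | intermediate
11 | (2S,5R)-2-[(2R)-but-3-yn-2-yl]-2-methoxy-5-methyl-5-vinyloxolane | C=C[C@@]1(C)CC[C@](OC)(O1)[C@H](C)C#C | intermediate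
12 | dicyclohexyl{(1E,3R)-3-[(2S,5R)-2-methoxy-5-methyl-5-vinyloxolan-2-yl]but-1-en-1-yl}borane | C=C[C@@]1(C)CC[C@](OC)(O1)[C@H](C)/C=C/B(C2CCCCC2)C2CCCCC2 | intermediate
13 | (3R)-3-[(2S,5R)-2-methoxy-5-methyl-5-vinyloxolan-2-yl]butanal | C=C[C@@]1(C)CC[C@](OC)(O1)[C@H](C)CC=O | intermediate
14 | tetronic acid; furan-2,4(3H,5H)-dione | O=C1CC(=O)CO1 | starting material
15 | N-[(4-bromo-2-oxo-2,5-dihydrofuran-3-yl)methylidene]-N-methylmethanaminium bromide | C[N+](C)=CC1=C(Br)COC1=O.[Br-] | intermediate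
16 | 4-bromo-2-oxo-2,5-dihydrofuran-3-carbaldehyde | O=CC1=C(Br)COC1=O | intermediate
17 | 4-bromo-3-(hydroxymethyl)furan-2(5H)-one | OCC1=C(Br)COC1=O | intermediate
18 | 4-bromo-3-({[tert-butyl(dimethyl)silyl]oxy}methyl)furan-2(5H)-one | CC(C)(C)[Si](C)(C)OCC1=C(Br)COC1=O | intermediate
19 | dichloro[4-({[tert-butyl(dimethyl)silyl]oxy}methyl)-5-oxo-2,5-dihydrofuran-3-yl]chromium (trivalent chromium) | Cl[Cr](Cl)C1=C(CO[Si](C)(C)C(C)(C)C)C(=O)OC1 | intermediate
20 | 3-({[tert-butyl(dimethyl)silyl]oxy}methyl)-4-{(1S,3R)-1-hydroxy-3-[(2S,5R)-2-methoxy-5-methyl-5-vinyloxolan-2-yl]butyl}furan-2(5H)-one | C=C[C@@]1(C)CC[C@](OC)(O1)[C@H](C)C[C@H](O)C1=C(CO[Si](C)(C)C(C)(C)C)C(=O)OC1 | intermediate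
21 | 8-O-tert-butyldimethylsilyl ether of 20 | C=C[C@@]1(C)CC[C@](OC)(O1)[C@H](C)C[C@H](O[Si](C)(C)C(C)(C)C)C1=C(CO[Si](C)(C)C(C)(C)C)C(=O)OC1 | intermediate
22 | ozonide of 21: the vinyl group replaced by 1,2,4-trioxolan-3-yl (ring carbon unassigned) | C1OOC(O1)[C@@]2(C)CC[C@](OC)(O2)[C@H](C)C[C@H](O[Si](C)(C)C(C)(C)C)C3=C(CO[Si](C)(C)C(C)(C)C)C(=O)OC3 | intermediate
23 | (2R,5S)-5-{(2R,4S)-4-{[tert-butyl(dimethyl)silyl]oxy}-4-[4-({[tert-butyl(dimethyl)silyl]oxy}methyl)-5-oxo-2,5-dihydrofuran-3-yl]butan-2-yl}-5-methoxy-2-methyloxolane-2-carbaldehyde | O=C[C@@]1(C)CC[C@](OC)(O1)[C@H](C)C[C@H](O[Si](C)(C)C(C)(C)C)C1=C(CO[Si](C)(C)C(C)(C)C)C(=O)OC1 | intermediate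
24 | 2-silyloxyfuran of 23: (2R,5S)-5-{(2R,4S)-4-{[tert-butyl(dimethyl)silyl]oxy}-4-[5-{[tert-butyl(dimethyl)silyl]oxy}-4-({[tert-butyl(dimethyl)silyl]oxy}methyl)furan-3-yl]butan-2-yl}-5-methoxy-2-methyloxolane-2-carbaldehyde | O=C[C@@]1(C)CC[C@](OC)(O1)[C@H](C)C[C@H](O[Si](C)(C)C(C)(C)C)c1coc(O[Si](C)(C)C(C)(C)C)c1CO[Si](C)(C)C(C)(C)C | intermediate
25 | (1S,4R,8S,10R)-5,8,13-tris{[tert-butyl(dimethyl)silyl]oxy}-1,4-epoxy-1-methoxygermacr-7(11)-en-12,6-olide (C5 and C6 unassigned) | CC(C)(C)[Si](C)(C)OCC1=C2C(OC1=O)C(O[Si](C)(C)C(C)(C)C)[C@@]3(C)CC[C@](OC)(O3)[C@H](C)C[C@@H]2O[Si](C)(C)C(C)(C)C | intermediate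
26 | (1S,4R,5E,8S,10R)-8,13-bis{[tert-butyl(dimethyl)silyl]oxy}-1,4-epoxy-1-methoxygermacra-5,7(11)-dien-12,6-olide | CC(C)(C)[Si](C)(C)OCC1=C2/C(=C\[C@@]3(C)CC[C@](OC)(O3)[C@H](C)C[C@@H]2O[Si](C)(C)C(C)(C)C)OC1=O | intermediate
27 | (1S,4R,5E,8S,10R)-1,4-epoxy-8,13-dihydroxy-1-methoxygermacra-5,7(11)-dien-12,6-olide | OCC1=C2/C(=C\[C@@]3(C)CC[C@](OC)(O3)[C@H](C)C[C@@H]2O)OC1=O | intermediate
28 | (1S,4R,5E,8S,10R)-13-acetoxy-1,4-epoxy-8-hydroxy-1-methoxygermacra-5,7(11)-dien-12,6-olide | CC(=O)OCC1=C2/C(=C\[C@@]3(C)CC[C@](OC)(O3)[C@H](C)C[C@@H]2O)OC1=O | intermediate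
29 | {[tert-butyl(dimethyl)silyl]oxy}acetaldehyde | CC(C)(C)[Si](C)(C)OCC=O | starting material
30 | ethyl 2-(triphenyl-λ5-phosphanylidene)propanoate | CCOC(=O)C(C)=P(c1ccccc1)(c1ccccc1)c1ccccc1 | starting material
31 | ethyl (2E)-4-{[tert-butyl(dimethyl)silyl]oxy}-2-methylbut-2-enoate | CCOC(=O)/C(C)=C/CO[Si](C)(C)C(C)(C)C | intermediate
32 | (2E)-4-{[tert-butyl(dimethyl)silyl]oxy}-2-methylbut-2-enoic acid | OC(=O)/C(C)=C/CO[Si](C)(C)C(C)(C)C | intermediate
33 | (2E)-4-{[tert-butyl(dimethyl)silyl]oxy}-2-methylbut-2-enoic 2,4,6-trichlorobenzoic anhydride | O=C(OC(=O)/C(C)=C/CO[Si](C)(C)C(C)(C)C)c1c(Cl)cc(Cl)cc1Cl | intermediate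
34 | (1S,4R,5E,8S,10R)-13-acetoxy-8-{[(2E)-4-{[tert-butyl(dimethyl)silyl]oxy}-2-methylbut-2-enoyl]oxy}-1,4-epoxy-1-methoxygermacra-5,7(11)-dien-12,6-olide | CC(=O)OCC1=C2/C(=C\[C@@]3(C)CC[C@](OC)(O3)[C@H](C)C[C@@H]2OC(=O)/C(C)=C/CO[Si](C)(C)C(C)(C)C)OC1=O | intermediate
35 | (1S,4R,5E,8S,10R)-13-acetoxy-1,4-epoxy-1-hydroxy-8-{[(2E)-4-hydroxy-2-methylbut-2-enoyl]oxy}germacra-5,7(11)-dien-12,6-olide (CNP0154520.1) | CC(=O)OCC1=C2/C(=C\[C@@]3(C)CC[C@](O)(O3)[C@H](C)C[C@@H]2OC(=O)/C(C)=C/CO)OC1=O | target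

**Step count and risks**
Total steps: 20. Longest linear sequence: 14 steps from (R)-linalool (steps 1, 2, 4, 5, 6, 7, 11, 12, 13, 14, 15, 16, 19, 20).

Step 14 (proposed new method). The ring closure may lose to intermolecular aldol oligomerisation. The C1 ketal may also ionise under the silyl triflate and be captured by the silyloxyfuran at C6 in a six-membered closure. The fallback uses known reaction types and closes the ring at C7–C8 instead. It sets out from alkyne 11: ozonolysis of the vinyl group gives the alkynyl aldehyde F1. An intermolecular vinylogous Mukaiyama aldol reaction of F1 with bromobutenolide 18 (tBuMe2SiOTf, iPr2NEt, −78 °C, no DBU) gives the open-chain silyl aldol F2. Hydroboration and oxidation of the alkyne as in step 7 give the bromo aldehyde F3. An intramolecular Nozaki–Hiyama–Kishi coupling at high dilution closes the ten-membered ring to the macrocyclic alcohol F4, whose C8 configuration then rests on the ring. Silylation of F4 gives 25, here isolated, and DBU elimination brings the route back at 26.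

Step 11. Facial selectivity at C8 may be poor, or oxidative addition into the hindered, fully substituted vinyl bromide may be slow. The fallback sets out from 13 and 18: the coupling is run without the chiral ligand (CrCl2, NiCl2 cat., DMSO) and gives 20 together with its 8R epimer F5. The mixture is oxidised with Dess–Martin periodinane to the enone F6. Reduction with the (R)-CBS oxazaborolidine and catecholborane, in which the butenolide carbon acts as the large group, should give the 8S alcohol, and the route resumes at 20.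

Step 5. The α-branched β,γ-ynone may isomerise to the allenyl ketone, or C10 may epimerise, before or during ketalisation. The fallback postpones the oxidation until the alkyne is gone and sets out from diol 9. Selective silylation of the secondary alcohol (Et3SiCl, imidazole) gives the triethylsilyl ether F7. Hydroboration and oxidation give the aldehyde F8. Ni/Cr coupling with 18 as in step 11 gives the alcohol F9, and tBuMe2SiCl/imidazole gives the tris-silyl ether F10. PPTS in MeOH at 0 °C removes only the triethylsilyl group to give the diol F11. Dess–Martin oxidation gives the hydroxy ketone F12, which has no unsaturation next to C10, and PPTS/MeOH closes the methyl ketal, so the route resumes at 21.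

**Further compounds**
F1 | step 14 | (2R,5S)-5-[(2R)-but-3-yn-2-yl]-5-methoxy-2-methyloxolane-2-carbaldehyde | O=C[C@@]1(C)CC[C@](OC)(O1)[C@H](C)C#C
F2 | step 14 | 4-bromo-3-({[tert-butyl(dimethyl)silyl]oxy}methyl)-5-{[(2R,5S)-5-((2R)-but-3-yn-2-yl)-5-methoxy-2-methyloxolan-2-yl]({[tert-butyl(dimethyl)silyl]oxy})methyl}furan-2(5H)-one (two new centres unassigned) | CC(C)(C)[Si](C)(C)OCC1=C(Br)C(OC1=O)C(O[Si](C)(C)C(C)(C)C)[C@@]2(C)CC[C@](OC)(O2)[C@H](C)C#C
F3 | step 14 | (3R)-3-{(2S,5R)-5-[(4-bromo-3-({[tert-butyl(dimethyl)silyl]oxy}methyl)-5-oxo-2,5-dihydrofuran-2-yl)({[tert-butyl(dimethyl)silyl]oxy})methyl]-2-methoxy-5-methyloxolan-2-yl}butanal | CC(C)(C)[Si](C)(C)OCC1=C(Br)C(OC1=O)C(O[Si](C)(C)C(C)(C)C)[C@@]2(C)CC[C@](OC)(O2)[C@H](C)CC=O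
F4 | step 14 | (1S,4R,8S,10R)-5,13-bis{[tert-butyl(dimethyl)silyl]oxy}-1,4-epoxy-8-hydroxy-1-methoxygermacr-7(11)-en-12,6-olide (C5 and C6 unassigned) | CC(C)(C)[Si](C)(C)OCC1=C2C(OC1=O)C(O[Si](C)(C)C(C)(C)C)[C@@]3(C)CC[C@](OC)(O3)[C@H](C)C[C@@H]2O
F5 | step 11 | 8R epimer of 20: 3-({[tert-butyl(dimethyl)silyl]oxy}methyl)-4-{(1R,3R)-1-hydroxy-3-[(2S,5R)-2-methoxy-5-methyl-5-vinyloxolan-2-yl]butyl}furan-2(5H)-one | C=C[C@@]1(C)CC[C@](OC)(O1)[C@H](C)C[C@@H](O)C1=C(CO[Si](C)(C)C(C)(C)C)C(=O)OC1
F6 | step 11 | 3-({[tert-butyl(dimethyl)silyl]oxy}methyl)-4-{(3R)-3-[(2S,5R)-2-methoxy-5-methyl-5-vinyloxolan-2-yl]butanoyl}furan-2(5H)-one | C=C[C@@]1(C)CC[C@](OC)(O1)[C@H](C)CC(=O)C1=C(CO[Si](C)(C)C(C)(C)C)C(=O)OC1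
F7 | step 5 | (3R,4S,7R)-3,7-dimethyl-4-(triethylsilyloxy)non-8-en-1-yn-7-ol | C=C[C@](C)(O)CC[C@H](O[Si](CC)(CC)CC)[C@H](C)C#C
F8 | step 5 | (3R,4S,7R)-7-hydroxy-3,7-dimethyl-4-(triethylsilyloxy)non-8-enal | C=C[C@](C)(O)CC[C@H](O[Si](CC)(CC)CC)[C@H](C)CC=O
F9 | step 5 | 3-({[tert-butyl(dimethyl)silyl]oxy}methyl)-4-[(1S,3R,4S,7R)-1,7-dihydroxy-3,7-dimethyl-4-(triethylsilyloxy)non-8-en-1-yl]furan-2(5H)-one | C=C[C@](C)(O)CC[C@H](O[Si](CC)(CC)CC)[C@H](C)C[C@H](O)C1=C(CO[Si](C)(C)C(C)(C)C)C(=O)OC1
F10 | step 5 | 1-O-tert-butyldimethylsilyl ether of F9 | C=C[C@](C)(O)CC[C@H](O[Si](CC)(CC)CC)[C@H](C)C[C@H](O[Si](C)(C)C(C)(C)C)C1=C(CO[Si](C)(C)C(C)(C)C)C(=O)OC1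
F11 | step 5 | 3-({[tert-butyl(dimethyl)silyl]oxy}methyl)-4-[(1S,3R,4S,7R)-1-{[tert-butyl(dimethyl)silyl]oxy}-4,7-dihydroxy-3,7-dimethylnon-8-en-1-yl]furan-2(5H)-one | C=C[C@](C)(O)CC[C@H](O)[C@H](C)C[C@H](O[Si](C)(C)C(C)(C)C)C1=C(CO[Si](C)(C)C(C)(C)C)C(=O)OC1
F12 | step 5 | 3-({[tert-butyl(dimethyl)silyl]oxy}methyl)-4-[(1S,3R,7R)-1-{[tert-butyl(dimethyl)silyl]oxy}-7-hydroxy-3,7-dimethyl-4-oxonon-8-en-1-yl]furan-2(5H)-one | C=C[C@](C)(O)CCC(=O)[C@H](C)C[C@H](O[Si](C)(C)C(C)(C)C)C1=C(CO[Si](C)(C)C(C)(C)C)C(=O)OC1
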